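**Retrosynthetic overview**
1. Target 30 ⇐ non-acidic cleavage of seven MOM ethers in 28 ⇐ double oxidation of bis-carbinol 27 ⇐ two aryllithium/aldehyde unions on bromo-aldehyde 18 (with aryl bromide 20 and enal 25).
2. 18 ⇐ ring-closing metathesis of the acyclic dienal 17. The cyclohexene is the only ring formed in the route (all arenes are bought in) and it closes after all three stereocentres are in place.
3. 17 ⇐ stereodivergent Ir/amine α-allylation of aldehyde 10 with racemic aryl vinyl carbinol 16 (sets the CHO-bearing and the neighbouring benzylic carbon).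
4. 10 ⇐ Rh-catalysed asymmetric conjugate arylation of dihydropyranone 4 (sets the third stereocentre), then MeLi, Wittig, oxidation.
5. Two resorcinol rings come from bromide 2 (from 4-bromoresorcinol); the third comes from resorcinol by ortho-formylation and bromination (aldehyde 15); the fourth arene comes from 4-hydroxybenzaldehyde.

Assumption: in step 11 the (R)-ligand is taken to give the (S) benzylic carbon and the (S)-amine the (R) α-carbon; if the ligand sense proves opposite, its antipode is used and nothing else changes.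

**Step 1**
Reactants: 1 4-bromoresorcinol
Product: 2 1-bromo-2,4-bis(methoxymethoxy)benzene
Conditions: NaH, MOMCl, DMF, 0 °C → rt
Reagents that add atoms: chloromethyl methyl ether, COCCl
Why: Williamson-type O-alkylation of both phenoxides (MOM protection) gives the common precursor of two aryl fragments; no stereocentre.

**Step 2**
Reactants: 3 but-3-enoic acid
Product: 4 5,6-dihydro-2H-pyran-2-one
Conditions: (CH2O)n, H2SO4 (cat.), AcOH, reflux
Reagents that add atoms: paraformaldehyde (as formaldehyde), C=O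
Why: Prins reaction of formaldehyde at the terminal alkene, lactonisation and proton loss give the conjugated δ-lactone from very cheap inputs.

**Step 3**
Reactants: 2 1-bromo-2,4-bis(methoxymethoxy)benzene; 4 5,6-dihydro-2H-pyran-2-one
Product: 7 (4R)-4-[2,4-bis(methoxymethoxy)phenyl]oxan-2-one, via aryllithium 5 (not isolated), via lithium aryltrimethoxyborate 6 (not isolated)
Conditions: 2 (2.5 equiv), n-BuLi, Et2O, −78 °C; B(OMe)3, → rt; then 4, Rh(acac)(C2H4)2 (3 mol%), (R)-BINAP, dioxane/H2O, 100 °C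
Reagents that add atoms: none
Why: Br–Li exchange and borate formation feed a Hayashi–Miyaura Rh-catalysed asymmetric 1,4-addition, in which (R)-BINAP directs aryl transfer to the enoate face that gives the (R) benzylic centre.

**Step 4**
Reactants: 7 (4R)-4-[2,4-bis(methoxymethoxy)phenyl]oxan-2-one
Product: 8 (4R)-4-[2,4-bis(methoxymethoxy)phenyl]-6-hydroxyhexan-2-one (in equilibrium with its cyclic hemiketal)
Conditions: MeLi (1.05 equiv), THF, −78 °C; then H2O
Reagents that add atoms: methyllithium, [Li]C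
Why: Mono-addition of MeLi to the lactone stops at the tetrahedral lactolate at −78 °C and gives the methyl ketone on work-up, leaving the stereocentre untouched.

**Step 5**
Reactants: 8 (4R)-4-[2,4-bis(methoxymethoxy)phenyl]-6-hydroxyhexan-2-one
Product: 9 (3S)-3-[2,4-bis(methoxymethoxy)phenyl]-5-methylhex-5-en-1-ol
Conditions: Ph3PCH3Br, KOtBu (3 equiv each), THF, 0 °C → rt
Reagents that add atoms: methyltriphenylphosphonium bromide (its ylide delivers CH2), C[P+](c1ccccc1)(c1ccccc1)c1ccccc1.[Br-]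
Why: Wittig methylenation of the open keto form installs the 1,1-disubstituted alkene for the later ring closure (the descriptor changes from R to S only through priorities).

**Step 6**
Reactants: 9 (3S)-3-[2,4-bis(methoxymethoxy)phenyl]-5-methylhex-5-en-1-ol
Product: 10 (3S)-3-[2,4-bis(methoxymethoxy)phenyl]-5-methylhex-5-enal
Conditions: Dess–Martin periodinane, NaHCO3, CH2Cl2, 0 °C → rt
Reagents that add atoms: none
Why: Buffered Dess–Martin oxidation takes the primary alcohol to the aldehyde without touching the MOM ethers, the alkene or the β-stereocentre.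

**Step 7**
Reactants: 11 resorcinol
Product: 12 1,3-bis(methoxymethoxy)benzene
Conditions: NaH, MOMCl, DMF, 0 °C → rt
Reagents that add atoms: chloromethyl methyl ether, COCCl
Why: Williamson-type O-alkylation of both phenoxides (MOM protection) installs the two directing groups for the next step; no stereocentre.

**Step 8**
Reactants: 12 1,3-bis(methoxymethoxy)benzene
Product: 14 2,6-bis(methoxymethoxy)benzaldehyde, via aryllithium 13 (not isolated)
Conditions: n-BuLi, TMEDA, THF, 0 °C; DMF; then H2O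
Reagents that add atoms: N,N-dimethylformamide, CN(C)C=O
Why: Directed ortho-metalation occurs at the carbon flanked by both MOM ethers, and DMF formylates the aryllithium there.

**Step 9**
Reactants: 14 2,6-bis(methoxymethoxy)benzaldehyde
Product: 15 3-bromo-2,6-bis(methoxymethoxy)benzaldehyde
Conditions: NBS (1.05 equiv), MeCN, 0 °C → rt
Reagents that add atoms: N-bromosuccinimide, O=C1CCC(=O)N1Br
Why: Electrophilic aromatic bromination goes to the position ortho to one MOM ether, para to the other and meta to the formyl group (the two such positions are equivalent), and the first bromine slows a second substitution.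

**Step 10**
Reactants: 15 3-bromo-2,6-bis(methoxymethoxy)benzaldehyde
Product: 16 rac-1-[3-bromo-2,6-bis(methoxymethoxy)phenyl]prop-2-en-1-ol
Conditions: CH2=CHMgBr, THF, −78 → 0 °C; then H2O
Reagents that add atoms: vinylmagnesium bromide, C=C[Mg]Br
Why: Grignard 1,2-addition gives the racemic branched allylic alcohol, which is the substrate type the enantioconvergent Ir allylation needs.

**Step 11**
Reactants: 10 (3S)-3-[2,4-bis(methoxymethoxy)phenyl]-5-methylhex-5-enal; 16 rac-1-[3-bromo-2,6-bis(methoxymethoxy)phenyl]prop-2-en-1-ol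
Product: 17 (2R,3S)-3-[2,4-bis(methoxymethoxy)phenyl]-2-[(1S)-1-[3-bromo-2,6-bis(methoxymethoxy)phenyl]prop-2-en-1-yl]-5-methylhex-5-enal
Conditions: 10 (2 equiv, excess recovered), [Ir(cod)Cl]2 (3 mol%), (R)-4-(5H-dibenzo[b,f]azepin-5-yl)dinaphtho[2,1-d:1′,2′-f][1,3,2]dioxaphosphepine (12 mol%), (S)-α,α-bis[3,5-bis(trifluoromethyl)phenyl]prolinol TMS ether (15 mol%), ZnBr2 (7.5 mol%), ClCH2CH2Cl, 25 °C
Reagents that add atoms: none
Why: In this dual Ir-allylic-substitution/enamine α-alkylation the catalyst formed from [Ir(cod)Cl]2 and the phosphoramidite-olefin ligand converts both enantiomers of 16 into one π-allyl and fixes the benzylic centre, while the prolinol-ether enamine shields one face and fixes the α-centre, with catalyst control expected to dominate over the existing β-aryl centre.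

**Step 12**
Reactants: 17 the dienal from step 11
Product: 18 (1R,2S,6S)-6-[2,4-bis(methoxymethoxy)phenyl]-2-[3-bromo-2,6-bis(methoxymethoxy)phenyl]-4-methylcyclohex-3-ene-1-carbaldehyde
Conditions: second-generation Grubbs catalyst RuCl2(=CHPh)(PCy3)(H2IMes) (5 mol%), CH2Cl2, 40 °C
Reagents that add atoms: none
Why: Ring-closing metathesis between the vinyl and the 1,1-disubstituted alkene closes the six-membered ring with its trisubstituted C=C and expels ethylene, without touching any stereocentre.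

**Step 13**
Reactants: 2 1-bromo-2,4-bis(methoxymethoxy)benzene
Product: 20 1-bromo-2,4-bis(methoxymethoxy)-3-(3-methylbut-2-en-1-yl)benzene, via aryllithium 19 (not isolated)
Conditions: LiN(iPr)2, THF, −78 °C; prenyl bromide, −78 °C → rt
Reagents that add atoms: prenyl bromide (1-bromo-3-methylbut-2-ene), CC(C)=CCBr
Why: Directed ortho-metalation with an amide base (no Br–Li exchange) occurs at the carbon flanked by both MOM ethers, and SN2 alkylation with the allylic bromide places the prenyl group between the two oxygens.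

**Step 14**
Reactants: 20 1-bromo-2,4-bis(methoxymethoxy)-3-(3-methylbut-2-en-1-yl)benzene; 18 the cyclohexene carbaldehyde
Product: 22 [(1R,2S,6S)-6-[2,4-bis(methoxymethoxy)phenyl]-2-[3-bromo-2,6-bis(methoxymethoxy)phenyl]-4-methylcyclohex-3-en-1-yl][2,4-bis(methoxymethoxy)-3-(3-methylbut-2-en-1-yl)phenyl]methanol (both carbinol epimers), via aryllithium 21 (not isolated)
Conditions: 20 (1.3 equiv), n-BuLi, THF, −78 °C; then 18, −78 °C; then H2O
Reagents that add atoms: none
Why: Br–Li exchange followed by fast 1,2-addition of the aryllithium to the aldehyde at −78 °C outruns enolisation, and the new carbinol centre is irrelevant because it is oxidised later.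

**Step 15**
Reactants: 23 4-hydroxybenzaldehyde
Product: 24 4-(methoxymethoxy)benzaldehyde
Conditions: NaH, MOMCl, DMF, 0 °C → rt
Reagents that add atoms: chloromethyl methyl ether, COCCl
Why: MOM protection of the phenoxide by O-alkylation.

**Step 16**
Reactants: 24 4-(methoxymethoxy)benzaldehyde
Product: 25 (2E)-3-[4-(methoxymethoxy)phenyl]prop-2-enal
Conditions: Ph3P=CHCHO (1.1 equiv), toluene, 80 °C
Reagents that add atoms: (triphenylphosphoranylidene)acetaldehyde, O=CC=P(c1ccccc1)(c1ccccc1)c1ccccc1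
Why: Wittig reaction with the stabilised ylide gives the two-carbon homologated enal with E geometry.

**Step 17**
Reactants: 22 the carbinol from step 14; 25 (2E)-3-[4-(methoxymethoxy)phenyl]prop-2-enal
Product: 27 (2E)-1-[3-[(1S,5S,6R)-6-[hydroxy[2,4-bis(methoxymethoxy)-3-(3-methylbut-2-en-1-yl)phenyl]methyl]-5-[2,4-bis(methoxymethoxy)phenyl]-3-methylcyclohex-2-en-1-yl]-2,4-bis(methoxymethoxy)phenyl]-3-[4-(methoxymethoxy)phenyl]prop-2-en-1-ol (carbinol epimers), via dilithio species 26 (not isolated)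
Conditions: t-BuLi (3.2 equiv), THF, −78 °C; then 25 (1.5 equiv), −78 °C; then H2O
Reagents that add atoms: none
Why: The first equivalent of t-BuLi makes the alkoxide, two more effect Br–Li exchange, and the aryllithium adds 1,2 to the enal, carrying the E alkene of the future chalcone into the molecule.

**Step 18**
Reactants: 27 the bis-carbinol
Product: 28 (2E)-1-[3-[(1S,5S,6R)-6-[2,4-bis(methoxymethoxy)-3-(3-methylbut-2-en-1-yl)benzoyl]-5-[2,4-bis(methoxymethoxy)phenyl]-3-methylcyclohex-2-en-1-yl]-2,4-bis(methoxymethoxy)phenyl]-3-[4-(methoxymethoxy)phenyl]prop-2-en-1-one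
Conditions: Dess–Martin periodinane (3 equiv), NaHCO3, CH2Cl2, 0 °C → rt
Reagents that add atoms: none
Why: Buffered Dess–Martin oxidation converts both the benzylic and the allylic-benzylic carbinol to ketones in one operation under near-neutral conditions that do not epimerise the new α-stereocentre.

**Step 19**
Reactants: 28 the hepta-MOM diketone
Product: 30 (2E)-1-[3-[(1S,5S,6R)-6-[2,4-dihydroxy-3-(3-methylbut-2-en-1-yl)benzoyl]-5-(2,4-dihydroxyphenyl)-3-methylcyclohex-2-en-1-yl]-2,4-dihydroxyphenyl]-3-(4-hydroxyphenyl)prop-2-en-1-one, via heptakis(trimethylsilyl) ether 29 (not isolated)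
Conditions: TMSOTf (14 equiv), 2,2′-bipyridyl (21 equiv), MeCN, 0 °C → rt; then H2O, rt
Reagents that add atoms: none
Why: Silyl triflate/bipyridyl acetal cleavage turns each aryl MOM ether into an aryl silyl ether that water hydrolyses, so no free phenol meets strong acid (which would risk chroman formation, ketalisation or epimerisation) and no base touches the α-stereocentre.

**Compound list**
1 | 4-bromoresorcinol | Oc1ccc(Br)c(O)c1 | starting material
2 | 1-bromo-2,4-bis(methoxymethoxy)benzene | COCOc1ccc(Br)c(OCOC)c1 | intermediate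
3 | but-3-enoic acid | C=CCC(=O)O | starting material
4 | 5,6-dihydro-2H-pyran-2-one | O=C1C=CCCO1 | intermediate
5 | [2,4-bis(methoxymethoxy)phenyl]lithium | [Li]c1ccc(OCOC)cc1OCOC | intermediate
6 | lithium [2,4-bis(methoxymethoxy)phenyl]trimethoxyborate | [Li+].CO[B-](OC)(OC)c1ccc(OCOC)cc1OCOC | intermediate
7 | (4R)-4-[2,4-bis(methoxymethoxy)phenyl]oxan-2-one | O=C1C[C@H](c2ccc(OCOC)cc2OCOC)CCO1 | intermediate
8 | (4R)-4-[2,4-bis(methoxymethoxy)phenyl]-6-hydroxyhexan-2-one | CC(=O)C[C@H](c1ccc(OCOC)cc1OCOC)CCO | intermediate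
9 | (3S)-3-[2,4-bis(methoxymethoxy)phenyl]-5-methylhex-5-en-1-ol | C=C(C)C[C@H](c1ccc(OCOC)cc1OCOC)CCO | intermediate
10 | (3S)-3-[2,4-bis(methoxymethoxy)phenyl]-5-methylhex-5-enal | C=C(C)C[C@H](c1ccc(OCOC)cc1OCOC)CC=O | intermediate
11 | resorcinol | Oc1cccc(O)c1 | starting material
12 | 1,3-bis(methoxymethoxy)benzene | COCOc1cccc(OCOC)c1 | intermediate
13 | [2,6-bis(methoxymethoxy)phenyl]lithium | [Li]c1c(OCOC)cccc1OCOC | intermediate
14 | 2,6-bis(methoxymethoxy)benzaldehyde | O=Cc1c(OCOC)cccc1OCOC | intermediate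
15 | 3-bromo-2,6-bis(methoxymethoxy)benzaldehyde | O=Cc1c(OCOC)ccc(Br)c1OCOC | intermediate
16 | rac-1-[3-bromo-2,6-bis(methoxymethoxy)phenyl]prop-2-en-1-ol | C=CC(O)c1c(OCOC)ccc(Br)c1OCOC | intermediate
17 | (2R,3S)-3-[2,4-bis(methoxymethoxy)phenyl]-2-[(1S)-1-[3-bromo-2,6-bis(methoxymethoxy)phenyl]prop-2-en-1-yl]-5-methylhex-5-enal | O=C[C@@H]([C@@H](c1c(OCOC)ccc(Br)c1OCOC)C=C)[C@@H](c1ccc(OCOC)cc1OCOC)CC(C)=C | intermediate
18 | (1R,2S,6S)-6-[2,4-bis(methoxymethoxy)phenyl]-2-[3-bromo-2,6-bis(methoxymethoxy)phenyl]-4-methylcyclohex-3-ene-1-carbaldehyde | O=C[C@H]1[C@@H](c2c(OCOC)ccc(Br)c2OCOC)C=C(C)C[C@@H]1c1ccc(OCOC)cc1OCOC | intermediate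
19 | [3-bromo-2,6-bis(methoxymethoxy)phenyl]lithium | [Li]c1c(OCOC)ccc(Br)c1OCOC | intermediate
20 | 1-bromo-2,4-bis(methoxymethoxy)-3-(3-methylbut-2-en-1-yl)benzene | CC(C)=CCc1c(OCOC)ccc(Br)c1OCOC | intermediate
21 | [2,4-bis(methoxymethoxy)-3-(3-methylbut-2-en-1-yl)phenyl]lithium | CC(C)=CCc1c(OCOC)ccc([Li])c1OCOC | intermediate
22 | [(1R,2S,6S)-6-[2,4-bis(methoxymethoxy)phenyl]-2-[3-bromo-2,6-bis(methoxymethoxy)phenyl]-4-methylcyclohex-3-en-1-yl][2,4-bis(methoxymethoxy)-3-(3-methylbut-2-en-1-yl)phenyl]methanol (both carbinol epimers) | CC(C)=CCc1c(OCOC)ccc(C(O)[C@H]2[C@@H](c3c(OCOC)ccc(Br)c3OCOC)C=C(C)C[C@@H]2c2ccc(OCOC)cc2OCOC)c1OCOC | intermediate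
23 | 4-hydroxybenzaldehyde | O=Cc1ccc(O)cc1 | starting material
24 | 4-(methoxymethoxy)benzaldehyde | COCOc1ccc(C=O)cc1 | intermediate
25 | (2E)-3-[4-(methoxymethoxy)phenyl]prop-2-enal | COCOc1ccc(/C=C/C=O)cc1 | intermediate
26 | lithium alkoxide of 22 carrying C–Li in place of C–Br | CC(C)=CCc1c(OCOC)ccc(C(O[Li])[C@H]2[C@@H](c3c(OCOC)ccc([Li])c3OCOC)C=C(C)C[C@@H]2c2ccc(OCOC)cc2OCOC)c1OCOC | intermediate
27 | bis-carbinol: 22 with Br replaced by the (2E)-1-hydroxy-3-[4-(methoxymethoxy)phenyl]prop-2-en-1-yl group (carbinol epimers; full name in step 17) | CC(C)=CCc1c(OCOC)ccc(C(O)[C@H]2[C@@H](c3c(OCOC)ccc(C(O)/C=C/c4ccc(OCOC)cc4)c3OCOC)C=C(C)C[C@@H]2c2ccc(OCOC)cc2OCOC)c1OCOC | intermediate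
28 | hepta-MOM ether of 30 (full name in step 18) | CC(C)=CCc1c(OCOC)ccc(C(=O)[C@H]2[C@@H](c3c(OCOC)ccc(C(=O)/C=C/c4ccc(OCOC)cc4)c3OCOC)C=C(C)C[C@@H]2c2ccc(OCOC)cc2OCOC)c1OCOC | intermediate
29 | heptakis(trimethylsilyl) ether of 30 | CC(C)=CCc1c(O[Si](C)(C)C)ccc(C(=O)[C@H]2[C@@H](c3c(O[Si](C)(C)C)ccc(C(=O)/C=C/c4ccc(O[Si](C)(C)C)cc4)c3O[Si](C)(C)C)C=C(C)C[C@@H]2c2ccc(O[Si](C)(C)C)cc2O[Si](C)(C)C)c1O[Si](C)(C)C | intermediate
30 | (2E)-1-[3-[(1S,5S,6R)-6-[2,4-dihydroxy-3-(3-methylbut-2-en-1-yl)benzoyl]-5-(2,4-dihydroxyphenyl)-3-methylcyclohex-2-en-1-yl]-2,4-dihydroxyphenyl]-3-(4-hydroxyphenyl)prop-2-en-1-one (benzoyl cis to the chalcone aryl, trans to the 2,4-dihydroxyphenyl) | CC(C)=CCc1c(O)ccc(C(=O)[C@H]2[C@@H](c3c(O)ccc(C(=O)/C=C/c4ccc(O)cc4)c3O)C=C(C)C[C@@H]2c2ccc(O)cc2O)c1O | target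

**Totals**
Total steps: 19. Longest linear sequence: 11 (steps 1, 3, 4, 5, 6, 11, 12, 14, 17, 18, 19; the chain from 3 through step 2 is equally long).

**Steps most likely to fail**

Step 11 (dual Ir/amine allylation). The aldehyde is β-branched, the carbinol is 2,6-disubstituted, the MOM ethers meet the Lewis acid ZnBr2, and the existing centre may be mismatched with one catalyst. The fallback sets out from 10 and 16 and returns at 17 through an Ireland–Claisen rearrangement. Aldehyde 10 is oxidised (NaClO2, NaH2PO4, 2-methylbut-2-ene, t-BuOH/H2O) to (3S)-3-[2,4-bis(methoxymethoxy)phenyl]-5-methylhex-5-enoic acid F1. Carbinol 16 is transposed (Ph3SiOReO3 cat., Et2O, 0 °C) to the conjugated (2E)-3-[3-bromo-2,6-bis(methoxymethoxy)phenyl]prop-2-en-1-ol F2. DCC/DMAP esterification gives the cinnamyl-type ester F3. LiN(iPr)2 in THF/DMPU with Me3SiCl at −78 °C gives the silyl ketene acetal F4 (alkyl branch cis to OSiMe3), which on warming rearranges through a chair to the trimethylsilyl ester F5, hydrolysed on work-up to the 2,3-syn acid F6. The β-aryl centre biases the enolate face only moderately, so the epimeric syn acid is separated. LiAlH4 reduction gives the primary alcohol F7, and Dess–Martin oxidation gives 17.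

Step 17 (alkoxide/aryllithium generation and addition to the enal). Risks are incomplete exchange, protonation of the aryllithium and competing ortho-lithiation. The fallback sets out from 22 and returns at 28, building the chalcone by cross-coupling and aldol condensation. Stille coupling of 22 with tributyl(1-ethoxyvinyl)stannane (Pd(PPh3)4, toluene, 100 °C) gives the aryl enol ether F8, hydrolysed (PPTS, wet acetone) to the aryl methyl ketone F9. Claisen–Schmidt condensation of F9 with 24 (KOH, EtOH/H2O, rt; no epimerisable centre at the carbinol stage) gives the chalcone carbinol F10. Dess–Martin oxidation of the remaining carbinol gives 28.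

Step 19 (sevenfold MOM cleavage). Risks are incomplete cleavage and damage to the prenyl group, the ring alkene or the cis ketone. The fallback sets out from 28 and returns at 30 by a protecting-group exchange. Et3SiOTf/2,2′-bipyridyl (MeCN, 0 °C) converts 28 into the isolable heptakis(triethylsilyl) ether F11, which is purified on silica and then unmasked with Bu4NF/AcOH (THF, 0 °C) under buffered fluoride conditions.

**Further compounds**
F1 | step 11 | (3S)-3-[2,4-bis(methoxymethoxy)phenyl]-5-methylhex-5-enoic acid | C=C(C)C[C@H](c1ccc(OCOC)cc1OCOC)CC(=O)O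
F2 | step 11 | (2E)-3-[3-bromo-2,6-bis(methoxymethoxy)phenyl]prop-2-en-1-ol | OC/C=C/c1c(OCOC)ccc(Br)c1OCOC
F3 | step 11 | (2E)-3-[3-bromo-2,6-bis(methoxymethoxy)phenyl]prop-2-en-1-yl (3S)-3-[2,4-bis(methoxymethoxy)phenyl]-5-methylhex-5-enoate | C=C(C)C[C@H](c1ccc(OCOC)cc1OCOC)CC(=O)OC/C=C/c1c(OCOC)ccc(Br)c1OCOC
F4 | step 11 | trimethylsilyl ketene acetal of F3 (alkyl branch cis to OSiMe3) | C[Si](C)(C)O/C(OC/C=C/c1c(OCOC)ccc(Br)c1OCOC)=C\[C@@H](c1ccc(OCOC)cc1OCOC)CC(C)=C
F5 | step 11 | trimethylsilyl ester of F6 | C[Si](C)(C)OC(=O)[C@@H]([C@@H](c1c(OCOC)ccc(Br)c1OCOC)C=C)[C@@H](c1ccc(OCOC)cc1OCOC)CC(C)=C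
F6 | step 11 | (2R,3S)-3-[2,4-bis(methoxymethoxy)phenyl]-2-[(1S)-1-[3-bromo-2,6-bis(methoxymethoxy)phenyl]prop-2-en-1-yl]-5-methylhex-5-enoic acid | OC(=O)[C@@H]([C@@H](c1c(OCOC)ccc(Br)c1OCOC)C=C)[C@@H](c1ccc(OCOC)cc1OCOC)CC(C)=C
F7 | step 11 | (2R,3S)-3-[2,4-bis(methoxymethoxy)phenyl]-2-[(1S)-1-[3-bromo-2,6-bis(methoxymethoxy)phenyl]prop-2-en-1-yl]-5-methylhex-5-en-1-ol | OC[C@@H]([C@@H](c1c(OCOC)ccc(Br)c1OCOC)C=C)[C@@H](c1ccc(OCOC)cc1OCOC)CC(C)=C
F8 | step 17 | 22 with Br replaced by 1-ethoxyvinyl | CC(C)=CCc1c(OCOC)ccc(C(O)[C@H]2[C@@H](c3c(OCOC)ccc(C(=C)OCC)c3OCOC)C=C(C)C[C@@H]2c2ccc(OCOC)cc2OCOC)c1OCOC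
F9 | step 17 | 22 with Br replaced by acetyl | CC(C)=CCc1c(OCOC)ccc(C(O)[C@H]2[C@@H](c3c(OCOC)ccc(C(C)=O)c3OCOC)C=C(C)C[C@@H]2c2ccc(OCOC)cc2OCOC)c1OCOC
F10 | step 17 | 22 with Br replaced by (2E)-3-[4-(methoxymethoxy)phenyl]prop-2-enoyl | CC(C)=CCc1c(OCOC)ccc(C(O)[C@H]2[C@@H](c3c(OCOC)ccc(C(=O)/C=C/c4ccc(OCOC)cc4)c3OCOC)C=C(C)C[C@@H]2c2ccc(OCOC)cc2OCOC)c1OCOC
F11 | step 19 | heptakis(triethylsilyl) ether of 30 | CC(C)=CCc1c(O[Si](CC)(CC)CC)ccc(C(=O)[C@H]2[C@@H](c3c(O[Si](CC)(CC)CC)ccc(C(=O)/C=C/c4ccc(O[Si](CC)(CC)CC)cc4)c3O[Si](CC)(CC)CC)C=C(C)C[C@@H]2c2ccc(O[Si](CC)(CC)CC)cc2O[Si](CC)(CC)CC)c1O[Si](CC)(CC)CC
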